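## Analysis of the target

Eriosemaone D is 5,7-dihydroxy-3-(7-hydroxy-2,2-dimethyl-2H-chromen-6-yl)-4H-chromen-4-one. It is an isoflavone (rings A and C) whose ring B, attached at C3, carries a 2'-hydroxyl and is fused linearly, through the oxygen at C4' and the carbon C5', to a 2,2-dimethyl-2H-pyran (ring D). The molecule has no stereocentre and is achiral. The only geometric element is the cis alkene locked in ring D, so the problems are regiochemistry and functional-group tolerance, not configuration. The sensitive groups are the electron-rich styrene-type alkene of ring D (acid, electrophiles, oxidants, hydrogenation, UV light), the three phenols (the one at C5 is chelated to the C4 carbonyl) and the electrophilic C2 of the chromone. The synthesis is hard for three reasons: ring D must be fused at C5' and not at C3', the C3–C1' bond joins two oxygen-laden rings, and the three phenols must be freed at the end without touching ring D. The plan rests on ring A. With O1 on C8a and oxygens on C5 and C7 it is a 3,5-dioxygenated phenoxy group, whose two carbons ortho to O1 (the future C4a and C8) are equivalent by symmetry and activated by all three oxygens. Ring C can therefore be closed last at carbon, C4 to C4a, by an acylation that has only one possible site.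

## Retrosynthetic reasoning

**23 to 22.** The three O–H bonds of target 23 are traced back to three allyl ethers in 22. Allyl is chosen because it survives the acid of the ring closure and the bases used earlier. It is removed under neutral conditions by a zerovalent palladium catalyst with an amine as allyl acceptor, which leaves the ring D alkene and the chromone alone.

**22 to 20.** The C4–C4a bond of ring C is cut, which leads to the 3-aryloxyacrylic acid 20. The cut is made here because it is the only bond of ring C whose formation can have no regiochemical ambiguity: in 20 the two ortho carbons of the 3,5-bis(allyloxy)phenoxy ring are the same. What is gained is an open-chain precursor in which rings A and B are joined only through an enol ether and a carboxyl group. The forward reaction must activate the acid as the mixed anhydride 21, let the E alkene reach the cisoid geometry and acylate ring A without harming ring D.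

**20 to 16 and 18.** After the ester 19 is recognised as the source of the acid, the vinyl ether bond O1–C2 is cut. This divides the molecule into the ring A phenol 18 and the ring B enol tosylate 16. The forward reaction is an addition–elimination at the β-carbon of an acrylate. It joins the two halves late and uses both in near-equal amounts.

**16 to 12.** The tosylate 16 comes from the enol 14 and the sulfonyl chloride 15. The C2 carbon of the future chromone is removed as a formyl unit, so 14 goes back to the arylacetate 12 and the formate 13. A crossed Claisen condensation is the standard way to place one carbon at the oxidation level of a formyl group next to an ester.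

**12 to 7 and 8.** The bond between ring B and the acetate methylene is cut, giving the bromochromene 7 and the zinc enolate 8. The bromide ortho to the ring B oxygen cannot carry an allyl ether during this coupling. Zerovalent palladium would insert the aryl–palladium bond into the neighbouring allyl group (5-exo carbopalladation to a benzofuran) or ionise the ether. The oxygen is therefore silylated with 4 for the coupling, and the silyl ether of 9 is exchanged for allyl with 10 in one pot through the phenoxide 11.

**7 to 1 and 2.** Ring D is taken back from the chromene 7 to the chromanone 5 by way of the alcohol 6 (reduction, then loss of water), and 5 to the phenol 3. Cutting the aryl–carbonyl bond and the O1–C2 bond of 3 gives 4-bromoresorcinol 1 and the unsaturated acid 2. The bromine of 1 does two jobs: it blocks one position so that ring D can only fuse linearly, and it marks the carbon where the acetate side chain is later attached.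

**18 to 17 and 10.** The phenol 18 is phloroglucinol 17 with two of its three equivalent hydroxyls allylated by 10. The cut is trivial but statistical, and it is placed on the cheapest material of the route.

## Alternatives that were turned down

**Alternative 1: ring A built by benzannulation.** Here ring A is not bought but made. Four bonds (C4a–C5, C5–C6, C7–C8 and C8–C8a) are formed around a pre-existing 4-pyranone, which leads back to the diazoketone A2 and the silyloxyalkyne A3. In the forward step, irradiation of A2 triggers a Wolff rearrangement to a pyranonyl ketene. The ketene adds A3 to give a cyclobutenone, which opens to a dienylketene and closes by 6π electrocyclisation onto the C2=C3 bond of the pyranone, giving the isoflavone A1.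
- For it: one operation creates the whole of ring A. The polarity of the ynol ether places the free hydroxyl at C5 and the silyl ether at C7 without any symmetry argument. No acid is used. On the differentiation of the two ring A oxygens it is stronger than the chosen route.
- Against it: a 2H-chromene does not survive UV light (photochromic ring opening), so A1 has to carry a saturated chroman. The ring D alkene must then be introduced afterwards by dehydrogenation, followed by two different deprotections. The diazoketone needs an acid chloride and a diazoalkane on a pyranone that is itself an acceptor. The electrocyclisation has to engage an electron-poor vinylogous ester double bond. A3 is hydrolytically fragile.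
- Comparison: the route is longer and builds an arene that phloroglucinol 17 supplies ready-made. The chosen strategy offers commodity starting materials and a single-bond closure whose site is fixed by symmetry.

**Alternative 2: ring D closed last by hydroarylation.** The C5'–C4'' bond of ring D is cut, which leads to the isoflavone A5 carrying a 1,1-dimethylpropargyl ether at C4' and a bulky silyl ether at C2'. In the forward step Ph3PAuNTf2 (monovalent gold) activates the terminal alkyne and C5' attacks it in 6-endo fashion to give the chromene A4.
- For it: the isoflavone core can be assembled convergently by established coupling chemistry. Ring D appears only at the end under neutral conditions, so the acid-sensitive alkene is never exposed. On these two points it is stronger than the chosen route.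
- Against it: the regiochemistry of ring D depends only on a steric bias. C3', between two oxygens, is electronically the better nucleophile, and only the triisopropylsilyl group discourages attack there. A wrong fusion would appear at the last carbon–carbon bond-forming step as a hard-to-separate isomer. The tertiary propargyl ether must be installed on one of two phenols, and the acetal protecting groups must tolerate a Lewis-acidic gold cation and a final acidic deprotection next to the chromene.
- Comparison: the chosen strategy fixes the linear fusion in the first step through the bromine of 1 and unmasks the phenols without acid.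

**Alternative 3: ring C by aryne insertion.** Three bonds of ring C (O1–C8a, C4–C4a and O1–C2) are cut at once, giving the silyl triflate A7 as aryne precursor and the 3-methoxyacrylic acid A8. In the forward step CsF releases the 3,5-dioxygenated benzyne from A7. The carboxylate of A8 adds, the aryl anion attacks the acyl carbon so that the aryne is inserted into the C–O bond of the acid, and the resulting phenoxide displaces methoxide at C2 to give A6.
- For it: it is highly convergent and closes ring C in one flask under fluoride conditions that are harmless to the chromene. The alkoxy group next to the aryne steers the regiochemistry. The acid A8 is the ordinary methoxyacrylate and needs no vinylic substitution with a phenol. In bonds formed per step it is stronger than the chosen route.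
- Against it: A7 costs several steps from a phloroglucinol derivative (differentiation of the oxygens, ortho-silylation, triflation). After O-arylation, proton transfer competes with acyl migration and leads to aryl esters. The aryne can also react with the enol ether or the ring D alkene. The acetal groups of A6 have to be removed with acid in the presence of the chromene.
- Comparison: the chosen strategy uses the same ring A carbon as the nucleophile but takes it from the phenol 18 in one step. It relies on a well-precedented acylation and ends with a neutral deprotection.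

Key step: step 11

Remark on the chemistry: the double-bond geometry of 14 and 16 is not controlled and is assumed not to matter. The addition–elimination of step 9 passes through a freely rotating stabilised carbanion and should converge on the more stable E ester 19. Compound 16 is drawn as E.

## Route

Step 1
Reactants: 1 4-bromoresorcinol; 2 3-methylbut-2-enoic acid
Product: 3 6-bromo-7-hydroxy-2,2-dimethylchroman-4-one
Conditions: P2O5, MeSO3H, 70 °C
Reagents that add atoms: 3-methylbut-2-enoic acid (2), CC(C)=CC(=O)O
Why: Friedel–Crafts acylation at the carbon para to one hydroxyl and ortho to the other, followed by oxa-Michael closure of the ortho hydroxyl onto the enone, is the standard chromanone synthesis from resorcinols. The bromine occupies the other activated position, so only the linear 6-bromo-7-hydroxy isomer can form.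

Step 2
Reactants: 3 6-bromo-7-hydroxy-2,2-dimethylchroman-4-one; 4 chlorotriisopropylsilane
Product: 5 6-bromo-2,2-dimethyl-7-(triisopropylsilyloxy)chroman-4-one
Conditions: TIPSCl, imidazole, DMF, rt
Reagents that add atoms: chlorotriisopropylsilane (4), CC(C)[Si](Cl)(C(C)C)C(C)C
Why: Silylation of the phenol removes the acidic proton that would otherwise deactivate the ketone toward hydride as a vinylogous carboxylate. The bulky silyl ether is inert to zerovalent palladium, unlike an allyl ether ortho to the bromide.

Step 3
Reactants: 5 6-bromo-2,2-dimethyl-7-(triisopropylsilyloxy)chroman-4-one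
Product: 7 6-bromo-2,2-dimethyl-7-(triisopropylsilyloxy)-2H-chromene, via racemic chroman-4-ol 6 (not isolated)
Conditions: NaBH4, MeOH/THF, 0 °C to rt; then p-TsOH·H2O (cat.), toluene, 80 °C
Reagents that add atoms: none
Why: Hydride reduction gives the benzylic alcohol, whose stereocentre is lost again at once. Acid-catalysed dehydration proceeds through a benzylic cation stabilised by the para silyloxy group and the ring oxygen and gives the conjugated 2H-chromene.

Step 4
Reactants: 7 6-bromo-2,2-dimethyl-7-(triisopropylsilyloxy)-2H-chromene; 8 (2-methoxy-2-oxoethyl)zinc bromide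
Product: 9 methyl 2-[2,2-dimethyl-7-(triisopropylsilyloxy)-2H-chromen-6-yl]acetate
Conditions: BrZnCH2CO2Me, Pd2(dba)3 (cat.), XPhos, THF, 65 °C
Reagents that add atoms: (2-methoxy-2-oxoethyl)zinc bromide (8), COC(=O)C[Zn]Br
Why: Palladium-catalysed α-arylation of a Reformatsky zinc enolate (a Negishi-type coupling) works with electron-rich, ortho-substituted aryl bromides when a bulky biarylphosphine is used. The reagent is not basic, so the silyl ether and the chromene are untouched.

Step 5
Reactants: 9 methyl 2-[2,2-dimethyl-7-(triisopropylsilyloxy)-2H-chromen-6-yl]acetate; 10 allyl bromide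
Product: 12 methyl 2-[7-(allyloxy)-2,2-dimethyl-2H-chromen-6-yl]acetate, via cesium phenoxide 11 (not isolated)
Conditions: CsF, allyl bromide, DMF, rt
Reagents that add atoms: allyl bromide (10), C=CCBr
Why: Fluoride cleaves the aryl silyl ether and the phenoxide is trapped in the same flask by Williamson alkylation. The protecting group is thereby changed to the one that must survive the acid of step 11, now that no palladium step lies ahead before the last step.

Step 6
Reactants: 12 methyl 2-[7-(allyloxy)-2,2-dimethyl-2H-chromen-6-yl]acetate; 13 methyl formate
Product: 14 methyl 2-[7-(allyloxy)-2,2-dimethyl-2H-chromen-6-yl]-3-hydroxyprop-2-enoate (hydrogen-bonded Z enol, in equilibrium with the aldehyde tautomer)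
Conditions: NaH, HCO2Me, THF, 0 °C to rt; AcOH quench
Reagents that add atoms: methyl formate (13), COC=O
Why: Crossed Claisen condensation of an arylacetate enolate with a formate is the classical formylation used for 2-aryl-3-oxygenated acrylates. It is driven by formation of the stabilised enolate of the product.

Step 7
Reactants: 14 methyl 2-[7-(allyloxy)-2,2-dimethyl-2H-chromen-6-yl]-3-hydroxyprop-2-enoate; 15 p-toluenesulfonyl chloride
Product: 16 methyl (E)-2-[7-(allyloxy)-2,2-dimethyl-2H-chromen-6-yl]-3-(tosyloxy)prop-2-enoate
Conditions: TsCl, Et3N, N-methylimidazole (cat.), CH2Cl2, 0 °C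
Reagents that add atoms: p-toluenesulfonyl chloride (15), Cc1ccc(cc1)S(Cl)(=O)=O
Why: O-Sulfonylation of the enol of an α-formyl ester under amine base is a known route to enol tosylates. It turns the enol oxygen into a leaving group on the β-carbon under conditions free of acid.

Step 8
Reactants: 17 phloroglucinol; 10 allyl bromide
Product: 18 3,5-bis(allyloxy)phenol
Conditions: allyl bromide (2 equiv), K2CO3, DMF, 0 °C to rt; chromatography
Reagents that add atoms: allyl bromide (10), C=CCBr
Why: Williamson alkylation of the symmetrical triphenol in a dipolar aprotic solvent favours O-alkylation. The diether should be separable from the mono- and tri-ethers because the three differ by one free hydroxyl each.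

Step 9
Reactants: 16 methyl (E)-2-[7-(allyloxy)-2,2-dimethyl-2H-chromen-6-yl]-3-(tosyloxy)prop-2-enoate; 18 3,5-bis(allyloxy)phenol
Product: 19 methyl (E)-3-[3,5-bis(allyloxy)phenoxy]-2-[7-(allyloxy)-2,2-dimethyl-2H-chromen-6-yl]prop-2-enoate
Conditions: K2CO3, DMF, rt to 40 °C
Reagents that add atoms: 3,5-bis(allyloxy)phenol (18), Oc1cc(OCC=C)cc(OCC=C)c1
Why: Nucleophilic vinylic substitution by addition–elimination: the phenoxide adds to C3 of the acrylate and the ester- and aryl-stabilised carbanion expels tosylate. The carbanion is long-lived enough to let the product settle in the more stable E geometry.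

Step 10
Reactants: 19 methyl (E)-3-[3,5-bis(allyloxy)phenoxy]-2-[7-(allyloxy)-2,2-dimethyl-2H-chromen-6-yl]prop-2-enoate
Product: 20 (E)-3-[3,5-bis(allyloxy)phenoxy]-2-[7-(allyloxy)-2,2-dimethyl-2H-chromen-6-yl]prop-2-enoic acid
Conditions: LiOH·H2O, THF/H2O, 40 °C; then 1 M HCl to pH 3, 0 °C
Reagents that add atoms: lithium hydroxide, [Li+].[OH-]
Why: Saponification of 3-aryloxyacrylic esters to the acids is established. The aryloxy donor lowers the electrophilicity of C3, and the carboxylate, once formed, protects the enol ether from further attack; no alcohol cosolvent is used, so no alkoxide can exchange at C3.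

Step 11
Reactants: 20 (E)-3-[3,5-bis(allyloxy)phenoxy]-2-[7-(allyloxy)-2,2-dimethyl-2H-chromen-6-yl]prop-2-enoic acid
Product: 22 5,7-bis(allyloxy)-3-[7-(allyloxy)-2,2-dimethyl-2H-chromen-6-yl]-4H-chromen-4-one, via mixed trifluoroacetic anhydride 21 (not isolated)
Conditions: (CF3CO)2O, CH2Cl2 (0.02 M), 0 °C to rt
Reagents that add atoms: none
Why: The anhydride converts 20 into the mixed anhydride 21, which ionises to an acylium ion that can equally be written as the O-aryl oxocarbenium of a ketene; in this form C2–C3 is a single bond, so the E geometry relaxes to the cisoid rotamer in which the acyl carbon faces ring A. The ring carbon ortho to the ether oxygen, which is also ortho and para to the two allyloxy groups, then attacks the acyl carbon and loses a proton (intramolecular Friedel–Crafts acylation). The closest known reaction type is the acid- or anhydride-mediated cyclisation of 3-aryloxyacrylic acids to chromones. Ring C closes as a six-membered ring by attack on the acyl carbon with its oxygen left outside the ring (6-exo). No stereocentre is formed. The step needs site selectivity, and the substrate secures it: the two candidate carbons of ring A are equivalent by symmetry, they are far more nucleophilic than any carbon of ring B or of the ring D alkene, and ring B cannot reach the acyl carbon without forming a four-membered ring. High dilution disfavours intermolecular acylation, and the low temperature that the phloroglucinol-type nucleophile allows spares the ring D alkene and the allyl ethers from the trifluoroacetic acid released.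

Step 12
Reactants: 22 5,7-bis(allyloxy)-3-[7-(allyloxy)-2,2-dimethyl-2H-chromen-6-yl]-4H-chromen-4-one
Product: 23 eriosemaone D, 5,7-dihydroxy-3-(7-hydroxy-2,2-dimethyl-2H-chromen-6-yl)-4H-chromen-4-one
Conditions: Pd(PPh3)4 (cat.), morpholine, THF, rt
Reagents that add atoms: none
Why: Tsuji–Trost deallylation: zerovalent palladium ionises each aryl allyl ether to a π-allyl complex that morpholine intercepts. The conditions are neutral and non-reducing, so the ring D alkene and the chromone remain intact while all three phenols are freed.

## Compound list

1 | 4-bromoresorcinol | Oc1ccc(Br)c(O)c1 | starting material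
2 | 3-methylbut-2-enoic acid | CC(C)=CC(=O)O | starting material
3 | 6-bromo-7-hydroxy-2,2-dimethylchroman-4-one | CC1(C)CC(=O)c2cc(Br)c(O)cc2O1 | intermediate
4 | chlorotriisopropylsilane | CC(C)[Si](Cl)(C(C)C)C(C)C | starting material
5 | 6-bromo-2,2-dimethyl-7-(triisopropylsilyloxy)chroman-4-one | CC1(C)CC(=O)c2cc(Br)c(O[Si](C(C)C)(C(C)C)C(C)C)cc2O1 | intermediate
6 | 6-bromo-2,2-dimethyl-7-(triisopropylsilyloxy)chroman-4-ol (racemic, not isolated) | CC1(C)CC(O)c2cc(Br)c(O[Si](C(C)C)(C(C)C)C(C)C)cc2O1 | intermediate
7 | 6-bromo-2,2-dimethyl-7-(triisopropylsilyloxy)-2H-chromene | CC1(C)C=Cc2cc(Br)c(O[Si](C(C)C)(C(C)C)C(C)C)cc2O1 | intermediate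
8 | (2-methoxy-2-oxoethyl)zinc bromide | COC(=O)C[Zn]Br | starting material
9 | methyl 2-[2,2-dimethyl-7-(triisopropylsilyloxy)-2H-chromen-6-yl]acetate | COC(=O)Cc1cc2C=CC(C)(C)Oc2cc1O[Si](C(C)C)(C(C)C)C(C)C | intermediate
10 | allyl bromide | C=CCBr | starting material
11 | cesium 6-(2-methoxy-2-oxoethyl)-2,2-dimethyl-2H-chromen-7-olate (not isolated) | COC(=O)Cc1cc2C=CC(C)(C)Oc2cc1[O-].[Cs+] | intermediate
12 | methyl 2-[7-(allyloxy)-2,2-dimethyl-2H-chromen-6-yl]acetate | COC(=O)Cc1cc2C=CC(C)(C)Oc2cc1OCC=C | intermediate
13 | methyl formate | COC=O | starting material
14 | methyl (Z)-2-[7-(allyloxy)-2,2-dimethyl-2H-chromen-6-yl]-3-hydroxyprop-2-enoate (enol form) | COC(=O)/C(c1cc2C=CC(C)(C)Oc2cc1OCC=C)=C\O | intermediate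
15 | p-toluenesulfonyl chloride | Cc1ccc(cc1)S(Cl)(=O)=O | starting material
16 | methyl (E)-2-[7-(allyloxy)-2,2-dimethyl-2H-chromen-6-yl]-3-(tosyloxy)prop-2-enoate | COC(=O)/C(c1cc2C=CC(C)(C)Oc2cc1OCC=C)=C/OS(=O)(=O)c1ccc(C)cc1 | intermediate
17 | phloroglucinol | Oc1cc(O)cc(O)c1 | starting material
18 | 3,5-bis(allyloxy)phenol | Oc1cc(OCC=C)cc(OCC=C)c1 | intermediate
19 | methyl (E)-3-[3,5-bis(allyloxy)phenoxy]-2-[7-(allyloxy)-2,2-dimethyl-2H-chromen-6-yl]prop-2-enoate | COC(=O)/C(c1cc2C=CC(C)(C)Oc2cc1OCC=C)=C/Oc1cc(OCC=C)cc(OCC=C)c1 | intermediate
20 | (E)-3-[3,5-bis(allyloxy)phenoxy]-2-[7-(allyloxy)-2,2-dimethyl-2H-chromen-6-yl]prop-2-enoic acid | OC(=O)/C(c1cc2C=CC(C)(C)Oc2cc1OCC=C)=C/Oc1cc(OCC=C)cc(OCC=C)c1 | intermediate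
21 | (E)-3-[3,5-bis(allyloxy)phenoxy]-2-[7-(allyloxy)-2,2-dimethyl-2H-chromen-6-yl]prop-2-enoic trifluoroacetic anhydride (not isolated) | O=C(OC(=O)C(F)(F)F)/C(c1cc2C=CC(C)(C)Oc2cc1OCC=C)=C/Oc1cc(OCC=C)cc(OCC=C)c1 | intermediate
22 | 5,7-bis(allyloxy)-3-[7-(allyloxy)-2,2-dimethyl-2H-chromen-6-yl]-4H-chromen-4-one | C=CCOc1cc(OCC=C)c2c(c1)occ(-c1cc3C=CC(C)(C)Oc3cc1OCC=C)c2=O | intermediate
23 | eriosemaone D | CC1(C)C=Cc2cc(-c3coc4cc(O)cc(O)c4c3=O)c(O)cc2O1 | target

## Step count and least certain steps

Total step count: 12. Longest linear sequence: 11 steps (steps 1 to 7 and 9 to 12); step 8 is the one-step side branch to the ring A phenol.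

**Step 11 (key step).**
- What may go wrong: the activated E acid may fail to rotate into the cisoid geometry before it is consumed by intermolecular acylation or by addition of trifluoroacetate. The trifluoroacetic acid released may oligomerise the ring D alkene, and the reagent may trifluoroacetylate ring A directly.
- Fallback: it sets out from 12 (and from 17 with 10) and comes back to the route at 23. It makes the C4–C4a bond between two separate molecules, where no alkene geometry has to be reached, and closes ring C afterwards at O1–C2.
  - Saponification of 12 (LiOH, THF/H2O) gives 2-[7-(allyloxy)-2,2-dimethyl-2H-chromen-6-yl]acetic acid F1.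
  - Exhaustive allylation of 17 with 10 (K2CO3, DMF) gives 1,3,5-tris(allyloxy)benzene F2.
  - (CF3CO)2O in CH2Cl2 at 0 °C turns F1 into 2-[7-(allyloxy)-2,2-dimethyl-2H-chromen-6-yl]acetic trifluoroacetic anhydride F3. This acylates the symmetrical F2 at its only kind of ring carbon to give 2-[7-(allyloxy)-2,2-dimethyl-2H-chromen-6-yl]-1-[2,4,6-tris(allyloxy)phenyl]ethan-1-one F4.
  - Condensation of F4 with N,N-dimethylformamide dimethyl acetal (toluene, 90 °C) gives (E)-2-[7-(allyloxy)-2,2-dimethyl-2H-chromen-6-yl]-3-(dimethylamino)-1-[2,4,6-tris(allyloxy)phenyl]prop-2-en-1-one F5.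
  - Pd(PPh3)4 with morpholine removes the four allyl groups and gives (E)-3-(dimethylamino)-2-(7-hydroxy-2,2-dimethyl-2H-chromen-6-yl)-1-(2,4,6-trihydroxyphenyl)prop-2-en-1-one F6.
  - On treatment with AcOH an ortho hydroxyl of ring A adds to the enaminone carbon (6-endo; the ring B hydroxyl would need a disfavoured 5-endo closure) and dimethylamine is lost, which gives 23.

**Step 9.**
- What may go wrong: the phenoxide may attack sulfur instead of carbon (transfer of the sulfonyl group to the phenol with return of the enolate of 14), or the ambident phenoxide may attack through a ring carbon.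
- Fallback: it sets out from 14 and comes back at 19. It replaces the sulfonate by a leaving group that has no second electrophilic site. Deoxychlorination of the enol with Ph3P and CCl4 in MeCN gives methyl 2-[7-(allyloxy)-2,2-dimethyl-2H-chromen-6-yl]-3-chloroprop-2-enoate F7 (mixture of geometric isomers). Its addition–elimination with 18 (K2CO3, DMF) gives 19.

**Step 10.**
- What may go wrong: hydroxide may add to C3 and expel the aryloxide (loss of ring A) faster than it attacks the hindered ester carbonyl.
- Fallback: it sets out from 19 and comes back at 20. It changes the mechanism from attack at the acyl carbon to SN2 cleavage of the O–CH3 bond: LiI in refluxing EtOAc, then acidification, in the absence of any oxygen nucleophile. This fallback makes no new compound (F0).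

**Step 4.**
- What may go wrong: oxidative addition into the electron-rich C–Br bond beside the bulky silyl ether may be slow, so that protodebromination and self-condensation of the zinc enolate take over.
- Fallback: it sets out from 7 and comes back at 9 without a transition metal.
  - Bromine–lithium exchange (n-BuLi, THF, −78 °C, kept cold to prevent migration of silicon from oxygen to carbon) gives [2,2-dimethyl-7-(triisopropylsilyloxy)-2H-chromen-6-yl]lithium F8.
  - Opening of ethylene oxide with BF3·OEt2 at −78 °C gives 2-[2,2-dimethyl-7-(triisopropylsilyloxy)-2H-chromen-6-yl]ethan-1-ol F9.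
  - Oxidation with TEMPO (cat.) and PhI(OAc)2 in MeCN/H2O gives 2-[2,2-dimethyl-7-(triisopropylsilyloxy)-2H-chromen-6-yl]acetic acid F10.
  - Esterification with Me3SiCHN2 in MeOH/toluene gives 9.

**Step 8.**
- What may go wrong: under- and over-alkylation together with C-allylation of the ambident phloroglucinol anion may leave little of the diether.
- Fallback: it sets out from 10 and comes back at 18.
  - 5-Bromoresorcinol F11 is allylated at both hydroxyls with 10 (K2CO3, DMF) to give 1,3-bis(allyloxy)-5-bromobenzene F12.
  - Bromine–lithium exchange (n-BuLi, THF, −78 °C) gives [3,5-bis(allyloxy)phenyl]lithium F13.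
  - B(OMe)3 converts F13 into dimethyl [3,5-bis(allyloxy)phenyl]boronate F14.
  - Oxidation of F14 with H2O2 and NaOH gives 18.

## Further compounds

F1 | step 11 | 2-[7-(allyloxy)-2,2-dimethyl-2H-chromen-6-yl]acetic acid | OC(=O)Cc1cc2C=CC(C)(C)Oc2cc1OCC=C
F2 | step 11 | 1,3,5-tris(allyloxy)benzene | C=CCOc1cc(OCC=C)cc(OCC=C)c1
F3 | step 11 | 2-[7-(allyloxy)-2,2-dimethyl-2H-chromen-6-yl]acetic trifluoroacetic anhydride | O=C(Cc1cc2C=CC(C)(C)Oc2cc1OCC=C)OC(=O)C(F)(F)F
F4 | step 11 | 2-[7-(allyloxy)-2,2-dimethyl-2H-chromen-6-yl]-1-[2,4,6-tris(allyloxy)phenyl]ethan-1-one | O=C(Cc1cc2C=CC(C)(C)Oc2cc1OCC=C)c1c(OCC=C)cc(OCC=C)cc1OCC=C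
F5 | step 11 | (E)-2-[7-(allyloxy)-2,2-dimethyl-2H-chromen-6-yl]-3-(dimethylamino)-1-[2,4,6-tris(allyloxy)phenyl]prop-2-en-1-one | O=C(c1c(OCC=C)cc(OCC=C)cc1OCC=C)/C(c1cc2C=CC(C)(C)Oc2cc1OCC=C)=C/N(C)C
F6 | step 11 | (E)-3-(dimethylamino)-2-(7-hydroxy-2,2-dimethyl-2H-chromen-6-yl)-1-(2,4,6-trihydroxyphenyl)prop-2-en-1-one | O=C(c1c(O)cc(O)cc1O)/C(c1cc2C=CC(C)(C)Oc2cc1O)=C/N(C)C
F7 | step 9 | methyl 2-[7-(allyloxy)-2,2-dimethyl-2H-chromen-6-yl]-3-chloroprop-2-enoate (mixture of geometric isomers) | COC(=O)C(=CCl)c1cc2C=CC(C)(C)Oc2cc1OCC=C
F0 | step 10 | none | none
F8 | step 4 | [2,2-dimethyl-7-(triisopropylsilyloxy)-2H-chromen-6-yl]lithium | [Li]c1cc2C=CC(C)(C)Oc2cc1O[Si](C(C)C)(C(C)C)C(C)C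
F9 | step 4 | 2-[2,2-dimethyl-7-(triisopropylsilyloxy)-2H-chromen-6-yl]ethan-1-ol | OCCc1cc2C=CC(C)(C)Oc2cc1O[Si](C(C)C)(C(C)C)C(C)C
F10 | step 4 | 2-[2,2-dimethyl-7-(triisopropylsilyloxy)-2H-chromen-6-yl]acetic acid | OC(=O)Cc1cc2C=CC(C)(C)Oc2cc1O[Si](C(C)C)(C(C)C)C(C)C
F11 | step 8 | 5-bromoresorcinol | Oc1cc(O)cc(Br)c1
F12 | step 8 | 1,3-bis(allyloxy)-5-bromobenzene | C=CCOc1cc(Br)cc(OCC=C)c1
F13 | step 8 | [3,5-bis(allyloxy)phenyl]lithium | [Li]c1cc(OCC=C)cc(OCC=C)c1
F14 | step 8 | dimethyl [3,5-bis(allyloxy)phenyl]boronate | COB(OC)c1cc(OCC=C)cc(OCC=C)c1
A1 | alternative 1 | 5-hydroxy-3-[7-(methoxymethoxy)-2,2-dimethylchroman-6-yl]-7-(triisopropylsilyloxy)-4H-chromen-4-one | COCOc1cc2OC(C)(C)CCc2cc1-c1coc2cc(O[Si](C(C)C)(C(C)C)C(C)C)cc(O)c2c1=O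
A2 | alternative 1 | 2-(2-diazoacetyl)-5-[7-(methoxymethoxy)-2,2-dimethylchroman-6-yl]-4H-pyran-4-one | [N-]=[N+]=CC(=O)c1cc(=O)c(-c2cc3CCC(C)(C)Oc3cc2OCOC)co1
A3 | alternative 1 | (ethynyloxy)triisopropylsilane | C#CO[Si](C(C)C)(C(C)C)C(C)C
A4 | alternative 2 | 3-[2,2-dimethyl-7-(triisopropylsilyloxy)-2H-chromen-6-yl]-5,7-bis(methoxymethoxy)-4H-chromen-4-one | COCOc1cc(OCOC)c2c(c1)occ(-c1cc3C=CC(C)(C)Oc3cc1O[Si](C(C)C)(C(C)C)C(C)C)c2=O
A5 | alternative 2 | 5,7-bis(methoxymethoxy)-3-[4-(2-methylbut-3-yn-2-yloxy)-2-(triisopropylsilyloxy)phenyl]-4H-chromen-4-one | COCOc1cc(OCOC)c2c(c1)occ(-c1ccc(OC(C)(C)C#C)cc1O[Si](C(C)C)(C(C)C)C(C)C)c2=O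
A6 | alternative 3 | 5,7-bis(methoxymethoxy)-3-[7-(methoxymethoxy)-2,2-dimethyl-2H-chromen-6-yl]-4H-chromen-4-one | COCOc1cc(OCOC)c2c(c1)occ(-c1cc3C=CC(C)(C)Oc3cc1OCOC)c2=O
A7 | alternative 3 | 3,5-bis(methoxymethoxy)-2-(trimethylsilyl)phenyl trifluoromethanesulfonate | COCOc1cc(OCOC)c([Si](C)(C)C)c(OS(=O)(=O)C(F)(F)F)c1
A8 | alternative 3 | (E)-3-methoxy-2-[7-(methoxymethoxy)-2,2-dimethyl-2H-chromen-6-yl]prop-2-enoic acid | OC(=O)/C(c1cc2C=CC(C)(C)Oc2cc1OCOC)=C/OC
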